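**Retrosynthetic overview** (isochromene numbering: C1, O2, C3, C4, C4a, C5–C8, C8a)
1. Target 18 ⇒ tertiary alcohol 16 + octadecanoyl chloride 17 (acylation of the C7 oxygen comes last).
2. The carbocycle C4a–C5–C6–C7–C8–C8a of 16 ⇒ pyran acid chloride 13 (brings C8, C8a, C4a, C5 and C1 as a methoxy acetal) + lactic acid acetal 3 (brings C6, C7, 7-CH3, 7-O). Bonds C7–C8 (Claisen) and C5–C6 (vinylogous Dieckmann) form in one pot, followed by loss of pivalaldehyde and methanol.
3. Enabling feature: in the pyran ring the C5 methyl sits on C4a, cis to the C8 carbonyl across the tetrasubstituted C4a=C8a bond, so it is γ-acidic. C1 carries OMe as the leaving group for a terminal E1cB that creates C1=C8a and C4a=C5. The O–C7–C6(=O) unit is held in a temporary 1,3-dioxolan-4-one ring whose acetal carbon relays the lactate configuration to the quaternary C7.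
4. 13 ⇒ dihydropyranone ester 9 (MeCeCl2 addition, acid/methanol transposition, saponification) ⇒ δ-hydroxy-β-keto ester 6 + DMF dimethyl acetal ⇒ ethyl (3R)-3-hydroxybutanoate (source of C3).
5. Ring order: temporary dioxolanone and dihydropyran ring first, carbocycle last.

Key step: step 7

Assumption: the acetal carbon of the pyran intermediates 11 to 15 is carried as a mixture of epimers, because it becomes the sp2 carbon C1 of the target in step 7.

**Step 1**
Reactants: 1 (R)-lactic acid; 2 pivalaldehyde
Product: 3 (2R,5R)-2-tert-butyl-5-methyl-1,3-dioxolan-4-one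
Conditions: p-TsOH·H2O (cat.), H2SO4 (cat.), pentane, reflux, Dean–Stark; crystallisation from pentane at low temperature
Reagents that add atoms: none
Why: Acid-catalysed acetalisation of the α-hydroxy acid with azeotropic removal of water should give the dioxolanone, the new acetal centre being set cis to the methyl group under thermodynamic control and the cis isomer purified by crystallisation.

**Step 2**
Reactants: 4 ethyl (3R)-3-hydroxybutanoate; 5 methyl acetate
Product: 6 methyl (5R)-5-hydroxy-3-oxohexanoate
Conditions: 5, LiN(iPr)2 (3.5 equiv), THF, −78 °C; then 4, −78 to −30 °C; AcOH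
Reagents that add atoms: none
Why: Crossed Claisen condensation of an unprotected β-hydroxy ester with excess lithium ester enolate (the alkoxide suppresses self-condensation and the product is stored as its dianion) should give the δ-hydroxy-β-keto ester without touching the carbinol stereocentre.

**Step 3**
Reactants: 6 methyl (5R)-5-hydroxy-3-oxohexanoate; 7 N,N-dimethylformamide dimethyl acetal
Product: 9 methyl (2R)-2-methyl-4-oxo-3,4-dihydro-2H-pyran-5-carboxylate, via enaminone 8 (not isolated)
Conditions: Me2NCH(OMe)2, THF, rt; then BF3·OEt2, 0 °C
Reagents that add atoms: none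
Why: Aminomethylenation of the active methylene followed by acid-promoted intramolecular addition–elimination of the δ-hydroxyl on the enaminone should close the 2,3-dihydro-4H-pyran-4-one ring; no stereocentre is formed.

**Step 4**
Reactants: 9 methyl (2R)-2-methyl-4-oxo-3,4-dihydro-2H-pyran-5-carboxylate
Product: 11 methyl (6R)-2-methoxy-4,6-dimethyl-5,6-dihydro-2H-pyran-3-carboxylate as a mixture of C2 epimers, via tertiary alcohol 10 (not isolated)
Conditions: MeMgBr, CeCl3, THF, −78 °C; NH4Cl (aq); then PPTS (cat.), MeOH, 0 °C
Reagents that add atoms: methylmagnesium bromide, C[Mg]Br; methanol, CO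
Why: Chemoselective 1,2-addition of the organocerium reagent MeCeCl2 to the ketone, then acid-mediated ionisation to the oxygen-stabilised allyl cation and capture by methanol at the acetal carbon (a Stork–Danheiser-type alkylative transposition stopped at the acetal), should give the tetrasubstituted enoate; the new acetal centre forms as an inconsequential mixture because it is removed in step 7.

**Step 5**
Reactants: 11 methyl (6R)-2-methoxy-4,6-dimethyl-5,6-dihydro-2H-pyran-3-carboxylate
Product: 12 lithium (6R)-2-methoxy-4,6-dimethyl-5,6-dihydro-2H-pyran-3-carboxylate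
Conditions: LiOH·H2O (1.05 equiv), THF/MeOH/H2O, 50 °C; evaporation, toluene azeotrope
Reagents that add atoms: lithium hydroxide, [Li+].[OH-]
Why: Saponification of the methyl ester under basic conditions, to which the acetal is inert, should give the dry lithium carboxylate and avoids the free acid that could ionise the acetal.

**Step 6**
Reactants: 12 lithium (6R)-2-methoxy-4,6-dimethyl-5,6-dihydro-2H-pyran-3-carboxylate
Product: 13 (6R)-2-methoxy-4,6-dimethyl-5,6-dihydro-2H-pyran-3-carbonyl chloride
Conditions: (COCl)2, pyridine (cat.), toluene, 0 °C to rt; filtered, concentrated, used at once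
Reagents that add atoms: oxalyl chloride, O=C(Cl)C(=O)Cl
Why: A carboxylate salt reacts with oxalyl chloride to give the acid chloride with evolution of CO and CO2 and without free HCl, which should preserve the acid-labile acetal.

**Step 7**
Reactants: 3 (2R,5R)-2-tert-butyl-5-methyl-1,3-dioxolan-4-one; 13 (6R)-2-methoxy-4,6-dimethyl-5,6-dihydro-2H-pyran-3-carbonyl chloride
Product: 16 (3R,7R)-7-hydroxy-3,7-dimethyl-3,4-dihydro-6H-isochromene-6,8(7H)-dione, via lithium enolate 14 (not isolated), via acyl dioxolanone 15 (not isolated)
Conditions: 3, LiN(iPr)2, THF, −78 °C; then 13, −78 °C; then LiN(SiMe3)2 (2.2 equiv), −78 to −20 °C; AcOH, −78 °C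
Reagents that add atoms: none
Why: Proposed new method: the lithium enolate 14 should be C-acylated by 13 on the face anti to the tert-butyl group (self-regeneration of stereocentres), which sets the quaternary C7 with the lactate configuration relayed through the acetal carbon; LiN(SiMe3)2 then removes a proton from the C5 methyl group, which sits cis to the C8 carbonyl on the tetrasubstituted C4a=C8a bond of the pyran ring, and the cross-conjugated dienolate attacks the dioxolanone carbonyl (C6) in a vinylogous Dieckmann condensation, a 6-(enolendo)-exo-trig closure of the carbocycle. Collapse of the tetrahedral intermediate opens the temporary dioxolanone ring and expels pivalaldehyde to free the C7 alkoxide, and a second deprotonation at the now doubly activated C5 triggers E1cB loss of methoxide from C1, which installs the C1=C8a and C4a=C5 double bonds of the dione chromophore. The closest known reaction types are the Claisen reaction of ester enolates with 1,3-dioxolan-4-ones that releases the aldehyde (tetronic acid synthesis), the Dieckmann closure of γ-deprotonated β-methyl enoates and o-toluates (Staunton–Weinreb annulation) and the E1cB elimination of β-alkoxy ketones; what has not been shown is their combination on an acyl dioxolanone to close a carbocycle. The only new stereocentre, C7, is controlled by the acetal tert-butyl group in the acylation and cannot epimerise afterwards because it is quaternary, while C3 is not touched. The step needs deprotonation at the exocyclic methyl and not at ring C4, which the primary C–H bonds and the hindered base favour and which is corrected by the fact that only the C5 dienolate can reach the lactone through a six-membered transition state; it also needs ring closure before loss of methoxide, which lithium chelation between the C8 carbonyl oxygen and the C1 methoxy group (turning the dioxolanone towards C5) and the activated, acylal-type lactone carbonyl should secure.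

**Step 8**
Reactants: 16 (3R,7R)-7-hydroxy-3,7-dimethyl-3,4-dihydro-6H-isochromene-6,8(7H)-dione; 17 octadecanoyl chloride
Product: 18 (3R,7R)-3,7-dimethyl-6,8-dioxo-3,4,7,8-tetrahydro-6H-isochromen-7-yl octadecanoate
Conditions: Et3N, DMAP (cat.), CH2Cl2, 0 °C to rt
Reagents that add atoms: none
Why: DMAP-catalysed acylation of the tertiary α-ketol with an acid chloride, a standard esterification for hindered tertiary alcohols, should give the stearate without change at C7, which carries no epimerisable hydrogen.

**Compound list**
1 | (R)-lactic acid, (2R)-2-hydroxypropanoic acid | C[C@@H](O)C(=O)O | starting material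
2 | pivalaldehyde, 2,2-dimethylpropanal | CC(C)(C)C=O | starting material
3 | (2R,5R)-2-tert-butyl-5-methyl-1,3-dioxolan-4-one | C[C@H]1O[C@@H](C(C)(C)C)OC1=O | intermediate
4 | ethyl (3R)-3-hydroxybutanoate | CCOC(=O)C[C@@H](C)O | starting material
5 | methyl acetate | COC(C)=O | starting material
6 | methyl (5R)-5-hydroxy-3-oxohexanoate | COC(=O)CC(=O)C[C@@H](C)O | intermediate
7 | N,N-dimethylformamide dimethyl acetal | COC(OC)N(C)C | starting material
8 | methyl (5R)-2-[(dimethylamino)methylidene]-5-hydroxy-3-oxohexanoate | COC(=O)C(=CN(C)C)C(=O)C[C@@H](C)O | intermediate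
9 | methyl (2R)-2-methyl-4-oxo-3,4-dihydro-2H-pyran-5-carboxylate | COC(=O)C1=CO[C@H](C)CC1=O | intermediate
10 | methyl (2R)-4-hydroxy-2,4-dimethyl-3,4-dihydro-2H-pyran-5-carboxylate (C4 epimers) | COC(=O)C1=CO[C@H](C)CC1(C)O | intermediate
11 | methyl (6R)-2-methoxy-4,6-dimethyl-5,6-dihydro-2H-pyran-3-carboxylate (C2 epimers) | COC(=O)C1=C(C)C[C@@H](C)OC1OC | intermediate
12 | lithium (6R)-2-methoxy-4,6-dimethyl-5,6-dihydro-2H-pyran-3-carboxylate (C2 epimers) | [Li+].[O-]C(=O)C1=C(C)C[C@@H](C)OC1OC | intermediate
13 | (6R)-2-methoxy-4,6-dimethyl-5,6-dihydro-2H-pyran-3-carbonyl chloride (C2 epimers) | O=C(Cl)C1=C(C)C[C@@H](C)OC1OC | intermediate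
14 | lithium (2R)-2-tert-butyl-5-methyl-1,3-dioxol-4-olate | [Li+].[O-]C1=C(C)O[C@@H](C(C)(C)C)O1 | intermediate
15 | (2R,5S)-2-tert-butyl-5-[(6R)-2-methoxy-4,6-dimethyl-5,6-dihydro-2H-pyran-3-carbonyl]-5-methyl-1,3-dioxolan-4-one (pyran C2 epimers) | C[C@@]1(C(=O)C2=C(C)C[C@@H](C)OC2OC)O[C@@H](C(C)(C)C)OC1=O | intermediate
16 | (3R,7R)-7-hydroxy-3,7-dimethyl-3,4-dihydro-6H-isochromene-6,8(7H)-dione | O[C@]1(C)C(=O)C=C2C[C@@H](C)OC=C2C1=O | intermediate
17 | octadecanoyl chloride (stearoyl chloride) | CCCCCCCCCCCCCCCCCC(=O)Cl | starting material
18 | (3R,7R)-3,7-dimethyl-6,8-dioxo-3,4,7,8-tetrahydro-6H-isochromen-7-yl octadecanoate | CCCCCCCCCCCCCCCCCC(=O)O[C@]1(C)C(=O)C=C2C[C@@H](C)OC=C2C1=O | target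

**Step count and risks**
Total step count: 8. Longest linear sequence: 7 steps (steps 2 to 8, from 4 to 18); step 1 is a one-step side branch.

The three steps most likely to fail:

1. Step 7 (proposed new method). In the first stage the enolate may be O-acylated, or the acid chloride may be dehydrochlorinated. In the second stage the base may remove a proton at ring C4 instead of the C5 methyl, methoxide may be lost before the ring closes, and alkoxide may cleave the non-enolisable β-keto lactone by a retro-Claisen reaction. The product may also suffer base-induced retro-oxa-Michael opening of its pyran ring, which would erase C3. The fallback uses known chemistry only, sets out from 13 and comes back at 16. Crossed Claisen acylation of the lithium enolate of methyl propanoate (LiN(iPr)2, THF, −78 °C) with 13 would give methyl 3-[(6R)-2-methoxy-4,6-dimethyl-5,6-dihydro-2H-pyran-3-yl]-2-methyl-3-oxopropanoate F1. Its dianion (KN(SiMe3)2, THF, −78 to 0 °C) would close the carbocycle by a polyketide-type Claisen cyclisation onto the methyl ester and lose methoxide from C1 to give (3R)-6-hydroxy-3,7-dimethyl-3,4-dihydro-8H-isochromen-8-one F2. Hydroxylation of this vinylogous acid at C7 with IBX (TFA, cat. Bu4NI, 1,2-dichloroethane), the established oxidation for this class, would give 16 together with its epimer (3R,7S)-7-hydroxy-3,7-dimethyl-3,4-dihydro-6H-isochromene-6,8(7H)-dione F3. The two are diastereomers and would be separated by chromatography, at the price of giving up control of C7.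

2. Step 4. The methyl nucleophile may add in conjugate fashion at the alkoxy-bearing ring carbon or attack the ester instead of the ketone. In the acidic stage the cation may lose a ring proton to form a 2H-pyran, whose reversible electrocyclic ring opening would erode the configuration at the methyl-bearing ring carbon. The fallback sets out from 9 and comes back at 11, and replaces carbonyl addition by olefination. Takai–Lombardo methylenation (Zn, CH2Br2, TiCl4, THF/CH2Cl2, 0 °C), which is non-basic and spares esters, would give methyl (2R)-2-methyl-4-methylidene-3,4-dihydro-2H-pyran-5-carboxylate F4. PPTS-catalysed 1,4-addition of methanol across this cross-conjugated dienol ether (protonation at the exocyclic CH2, capture at the acetal carbon) would then give 11.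

3. Step 6. The acetal may ionise under the activating conditions and the acid chloride may lose HCl to a vinylketene on handling. The fallback sets out from 11 and comes back at 15, and replaces acylation by aldol addition and oxidation. Reduction with iBu2AlH (CH2Cl2, −78 °C) would give [(6R)-2-methoxy-4,6-dimethyl-5,6-dihydro-2H-pyran-3-yl]methanol F5, and MnO2 (CH2Cl2) would give (6R)-2-methoxy-4,6-dimethyl-5,6-dihydro-2H-pyran-3-carbaldehyde F6. Aldol addition of enolate 14 (from 3, LiN(iPr)2, THF, −78 °C), anti to the tert-butyl group, would give (2R,5S)-2-tert-butyl-5-{hydroxy[(6R)-2-methoxy-4,6-dimethyl-5,6-dihydro-2H-pyran-3-yl]methyl}-5-methyl-1,3-dioxolan-4-one F7 as carbinol epimers. Oxidation with Dess–Martin periodinane (NaHCO3, CH2Cl2) would give 15, now isolated, which enters the LiN(SiMe3)2 stage of step 7.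

**Further compounds**
F1 | step 7 | methyl 3-[(6R)-2-methoxy-4,6-dimethyl-5,6-dihydro-2H-pyran-3-yl]-2-methyl-3-oxopropanoate | COC(=O)C(C)C(=O)C1=C(C)C[C@@H](C)OC1OC
F2 | step 7 | (3R)-6-hydroxy-3,7-dimethyl-3,4-dihydro-8H-isochromen-8-one | CC1=C(O)C=C2C[C@@H](C)OC=C2C1=O
F3 | step 7 | (3R,7S)-7-hydroxy-3,7-dimethyl-3,4-dihydro-6H-isochromene-6,8(7H)-dione | O[C@@]1(C)C(=O)C=C2C[C@@H](C)OC=C2C1=O
F4 | step 4 | methyl (2R)-2-methyl-4-methylidene-3,4-dihydro-2H-pyran-5-carboxylate | C=C1C[C@@H](C)OC=C1C(=O)OC
F5 | step 6 | [(6R)-2-methoxy-4,6-dimethyl-5,6-dihydro-2H-pyran-3-yl]methanol | OCC1=C(C)C[C@@H](C)OC1OC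
F6 | step 6 | (6R)-2-methoxy-4,6-dimethyl-5,6-dihydro-2H-pyran-3-carbaldehyde | O=CC1=C(C)C[C@@H](C)OC1OC
F7 | step 6 | (2R,5S)-2-tert-butyl-5-{hydroxy[(6R)-2-methoxy-4,6-dimethyl-5,6-dihydro-2H-pyran-3-yl]methyl}-5-methyl-1,3-dioxolan-4-one | C[C@@]1(C(O)C2=C(C)C[C@@H](C)OC2OC)O[C@@H](C(C)(C)C)OC1=O
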